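Rings: A hydroquinone ring, B para-phenylene, C catechol ring, D meta-phenylene. The route rests on disconnecting the ether bond between the ring D oxygen and C-1 of ring A. The free hydroxyl of ring A (C-4) lies para to that carbon, so it is carried as a formyl group that turns a C-1 fluoride into an SNAr electrophile. One operation joins O(ring D) to C-1(ring A) and closes the 18-membered macrocycle; Baeyer-Villiger oxidation later converts CHO into OH. The precursor is the open A-B-C-D chain: a 4-fluorobenzaldehyde ring A, both ethano bridges, the B-O-C ether, a ring C methyl ether and one free phenol on ring D.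

Key step: step 8

Remark: the Wittig reaction of step 2 is expected to give an E/Z mixture. It is carried on unseparated, and that bond is drawn without a descriptor, because step 7 saturates it. The target has no stereocentre.

Step 1
Reactants: 1 3-(benzyloxy)benzyl alcohol
Product: 2 [3-(benzyloxy)benzyl]triphenylphosphonium bromide
Conditions: PPh3·HBr, MeCN, reflux
Reagents that add atoms: triphenylphosphine hydrobromide, [Br-].[PH+](c1ccccc1)(c1ccccc1)c1ccccc1
Why: One-pot phosphonium salt formation, in which the benzylic alcohol is activated by HBr and displaced by PPh3, and the aryl benzyl ether tolerates this weakly acidic medium.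

Step 2
Reactants: 2 [3-(benzyloxy)benzyl]triphenylphosphonium bromide; 3 isovanillin (3-hydroxy-4-methoxybenzaldehyde)
Product: 5 5-[2-(3-benzyloxyphenyl)ethenyl]-2-methoxyphenol (E/Z mixture), via benzylidene ylide 4 (not isolated)
Conditions: KOtBu (2.3 equiv), THF, 0 °C to rt; 1 M HCl quench
Reagents that add atoms: none
Why: Wittig olefination in which one equivalent of base makes the semistabilised ylide 4 and a second makes the phenoxide of 3, whose charge sits meta to the formyl group and so does not switch the aldehyde off.

Step 3
Reactants: 5 5-[2-(3-benzyloxyphenyl)ethenyl]-2-methoxyphenol; 6 4-fluorobenzaldehyde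
Product: 7 4-{5-[2-(3-benzyloxyphenyl)ethenyl]-2-methoxyphenoxy}benzaldehyde (E/Z mixture)
Conditions: K2CO3, DMF, 120 °C
Reagents that add atoms: none
Why: Intermolecular SNAr (addition-elimination) of the only free phenol on a para-formyl-activated C–F bond, a routine diaryl ether synthesis that leaves the benzyl ether and the alkene alone.

Step 4
Reactants: 7 4-{5-[2-(3-benzyloxyphenyl)ethenyl]-2-methoxyphenoxy}benzaldehyde
Product: 8 4-[2-(3-benzyloxyphenyl)ethenyl]-1-methoxy-2-(4-vinylphenoxy)benzene (E/Z mixture)
Conditions: Ph3PCH3Br, KOtBu, THF, 0 °C to rt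
Reagents that add atoms: methyltriphenylphosphonium bromide, [Br-].C[P+](c1ccccc1)(c1ccccc1)c1ccccc1
Why: Wittig methylenation of a non-enolisable aryl aldehyde with the unstabilised ylide is fast at low temperature and touches no other group in 7.

Step 5
Reactants: 9 3-bromo-4-fluorobenzaldehyde
Product: 10 2-(3-bromo-4-fluorophenyl)-1,3-dioxolane
Conditions: ethylene glycol, p-TsOH·H2O (cat.), toluene, reflux, Dean-Stark trap
Reagents that add atoms: ethylene glycol, OCCO
Why: Acid-catalysed acetalisation with azeotropic removal of water masks the formyl group on the small building block, so no protection step falls on the main line.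

Step 6
Reactants: 8 4-[2-(3-benzyloxyphenyl)ethenyl]-1-methoxy-2-(4-vinylphenoxy)benzene; 10 2-(3-bromo-4-fluorophenyl)-1,3-dioxolane
Product: 11 bis-stilbene acetal 2-{4-fluoro-3-[(E)-2-(4-{5-[2-(3-benzyloxyphenyl)ethenyl]-2-methoxyphenoxy}phenyl)ethenyl]phenyl}-1,3-dioxolane
Conditions: Pd(OAc)2 (5 mol %), P(o-tol)3 (10 mol %), K2CO3, DMF, 110 °C
Reagents that add atoms: none
Why: Mizoroki-Heck reaction, in which the arylpalladium bromide inserts at the CH2 terminus of the unhindered vinyl group far faster than into the 1,2-diaryl alkene, syn β-hydride elimination gives the E alkene, and the basic medium keeps the acetal closed.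

Step 7
Reactants: 11 bis-stilbene acetal
Product: 13 seco fluoroaldehyde phenol 4-fluoro-3-{2-[4-(5-[2-(3-hydroxyphenyl)ethyl]-2-methoxyphenoxy)phenyl]ethyl}benzaldehyde, via acetal phenol 12 (not isolated)
Conditions: H2 (1 atm), Pd/C (10 wt %), solid NaHCO3, EtOAc–EtOH, rt; filter through Celite; then 1 M HCl, THF, rt
Reagents that add atoms: water, O
Why: Heterogeneous catalytic hydrogenation saturates both C=C bonds and hydrogenolyses the aryl benzyl ether in one pass while the acid-free medium preserves the dioxolane and the inert C–F bond, and acetal hydrolysis is started only after the catalyst is filtered off, so the free aldehyde never meets H2 on palladium.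

Step 8
Reactants: 13 seco fluoroaldehyde phenol
Product: 14 macrocyclic aldehyde (18-membered bis(bibenzyl) diether; ring A CHO para to the new O–ring D bond, ring C OMe)
Conditions: Cs2CO3 (4 equiv), 4 Å MS, DMSO, 100 °C, Ar; 13 in DMSO added by syringe pump over 16 h (final ca. 2 mM)
Reagents that add atoms: none
Why: Cs2CO3 deprotonates the ring D phenol, the phenoxide adds to the fluorine-bearing C-1 of ring A to give a Meisenheimer anion whose charge is delocalised onto the para formyl oxygen, and loss of fluoride rearomatises ring A (addition-elimination SNAr). The closest known reaction type is the macrocyclising SNAr etherification of activated fluoroarenes used for cyclic diaryl ether peptides and diarylheptanoids, joined to the everyday coupling of phenols with 4-fluorobenzaldehydes. The one new ring is the 18-membered macrocycle, closed end to end by O–C(aryl) bond formation; the nucleophile arrives from above the ring A plane, so the in-plane ethano chain at C-2 blocks it little and no metal has to be accommodated next to it. No stereocentre is formed. The step needs chemoselectivity and cyclisation over chain growth: 13 offers only one acidic O–H and only one C–F bond (the ring C oxygen is capped as OMe and the aldehyde has no α-hydrogen), and slow addition keeps the free phenoxide at very low stationary concentration. DMSO is used instead of an amide solvent so that no dimethylamine can compete for the C–F carbon over the long addition, and sieves exclude hydroxide that could start Cannizzaro or C–F hydrolysis chemistry.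

Step 9
Reactants: 14 macrocyclic aldehyde
Product: 16 macrocyclic ring A phenol with ring C methyl ether, via aryl formate 15 (not isolated)
Conditions: mCPBA (1.5 equiv), CH2Cl2, 0 °C to rt; aq Na2S2O3/NaHCO3 wash, concentrate; then K2CO3 (cat.), MeOH, rt
Reagents that add atoms: mCPBA (3-chloroperoxybenzoic acid), OOC(=O)c1cccc(Cl)c1
Why: Baeyer-Villiger oxidation, in which the ring A aryl group of the Criegee adduct, enriched by its para aryloxy and meta alkyl substituents, migrates to oxygen in preference to hydride, and the resulting formate 15 shields the phenol from peracid until carbonate-catalysed methanolysis releases it.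

Step 10
Reactants: 16 macrocyclic ring A phenol with ring C methyl ether
Product: 17 target CNP0135015.0
Conditions: BBr3 (4 equiv), CH2Cl2, −78 °C to rt; then H2O
Reagents that add atoms: none
Why: Lewis-acid aryl methyl ether cleavage, in which BBr3 binds the methoxy oxygen and bromide attacks the methyl carbon by SN2, while the two diaryl ether bonds offer no sp3 carbon and survive.

Compound list
1 | 3-(benzyloxy)benzyl alcohol | OCc1cccc(OCc2ccccc2)c1 | starting material
2 | [3-(benzyloxy)benzyl]triphenylphosphonium bromide | [Br-].c1ccc(cc1)COc1cccc(C[P+](c2ccccc2)(c2ccccc2)c2ccccc2)c1 | intermediate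
3 | isovanillin | COc1ccc(C=O)cc1O | starting material
4 | [3-(benzyloxy)benzylidene]triphenylphosphorane (ylide, not isolated) | c1ccc(cc1)COc1cccc(C=P(c2ccccc2)(c2ccccc2)c2ccccc2)c1 | intermediate
5 | 5-[2-(3-benzyloxyphenyl)ethenyl]-2-methoxyphenol (E/Z mixture) | COc1ccc(C=Cc2cccc(OCc3ccccc3)c2)cc1O | intermediate
6 | 4-fluorobenzaldehyde | O=Cc1ccc(F)cc1 | starting material
7 | 4-{5-[2-(3-benzyloxyphenyl)ethenyl]-2-methoxyphenoxy}benzaldehyde (E/Z mixture) | COc1ccc(C=Cc2cccc(OCc3ccccc3)c2)cc1Oc1ccc(C=O)cc1 | intermediate
8 | 4-[2-(3-benzyloxyphenyl)ethenyl]-1-methoxy-2-(4-vinylphenoxy)benzene (E/Z mixture) | COc1ccc(C=Cc2cccc(OCc3ccccc3)c2)cc1Oc1ccc(C=C)cc1 | intermediate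
9 | 3-bromo-4-fluorobenzaldehyde | O=Cc1ccc(F)c(Br)c1 | starting material
10 | 2-(3-bromo-4-fluorophenyl)-1,3-dioxolane | Fc1ccc(cc1Br)C1OCCO1 | intermediate
11 | bis-stilbene acetal (A–B alkene E, C–D alkene E/Z mixture; ring D OBn, ring A dioxolane) | COc1ccc(C=Cc2cccc(OCc3ccccc3)c2)cc1Oc1ccc(/C=C/c2cc(ccc2F)C2OCCO2)cc1 | intermediate
12 | acetal phenol 3-{2-[3-(4-{2-[5-(1,3-dioxolan-2-yl)-2-fluorophenyl]ethyl}phenoxy)-4-methoxyphenyl]ethyl}phenol (not isolated) | COc1ccc(CCc2cccc(O)c2)cc1Oc1ccc(CCc2cc(ccc2F)C2OCCO2)cc1 | intermediate
13 | seco fluoroaldehyde phenol | O=Cc1ccc(F)c(c1)CCc1ccc(cc1)Oc1cc(ccc1OC)CCc1cccc(O)c1 | intermediate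
14 | macrocyclic aldehyde, ring C methyl ether | O=Cc1ccc2c(c1)CCc1ccc(cc1)Oc1cc(ccc1OC)CCc1cccc(c1)O2 | intermediate
15 | macrocyclic ring A aryl formate, ring C methyl ether (not isolated) | O=COc1ccc2c(c1)CCc1ccc(cc1)Oc1cc(ccc1OC)CCc1cccc(c1)O2 | intermediate
16 | macrocyclic ring A phenol, ring C methyl ether | Oc1ccc2c(c1)CCc1ccc(cc1)Oc1cc(ccc1OC)CCc1cccc(c1)O2 | intermediate
17 | CNP0135015.0 | Oc1ccc2c(c1)CCc1ccc(cc1)Oc1cc(ccc1O)CCc1cccc(c1)O2 | target

Total step count: 10.
Longest linear sequence: 9 (steps 1, 2, 3, 4, 6, 7, 8, 9, 10). Step 5 is a one-step branch.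

Steps most likely to fail

Step 8. Ring closure may lose out to chain growth. Substitution at the ortho-alkylated carbon, activated only by a formyl group, needs heat. Intermolecular etherification or base-induced erosion of the aldehyde can then overtake cyclisation. The fallback makes the ring D–O–ring A ether intermolecularly and closes the macrocycle at the A–B bridge by an intramolecular Wittig reaction.
- It sets out from 7. NaBH4 in MeOH–THF should give benzylic alcohol F1.
- H2 over Pd/C in EtOAc saturates the alkene and removes the benzyl group to give phenol alcohol F2.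
- K2CO3 in DMF at 140 °C with 2-fluoro-5-methoxybenzaldehyde gives aldehyde alcohol F3. This is an ortho-formyl-activated SNAr, with the ring A oxygen already in place as OMe, and only the phenol is deprotonated.
- PPh3·HBr in refluxing MeCN gives formyl phosphonium bromide F4.
- Slow addition of F4 to NaOMe in CH2Cl2 closes the ring to macrocyclic stilbene F5.
- H2 over Pd/C gives macrocyclic dimethyl ether F6.
- BBr3 under the conditions of step 10 cleaves both methyl ethers, and the route is rejoined at 17.

Step 9. Hydride migration may compete with aryl migration in the peracid adduct, because ring A is only moderately electron-rich. That would be plain oxidation of the formyl group. The fallback removes the migrating hydrogen by passing through a methyl ketone.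
- It sets out from 14. MeMgBr in THF at 0 °C should give racemic secondary alcohol F7.
- MnO2 in CH2Cl2 gives methyl ketone F8.
- mCPBA with catalytic CF3CO2H in CH2Cl2 gives aryl acetate F9, since aryl migrates over methyl.
- K2CO3 in MeOH rejoins the route at 16.

Step 7. The benzylic acetal may be lost by hydrogenolysis, or opened early on an acidic catalyst and followed by over-reduction of the formyl carbon, while the slower benzyl ether cleavage is pushed to completion. The fallback avoids heterogeneous hydrogenation altogether.
- It sets out from 11. Diimide (TsNHNH2, NaOAc, THF–H2O, reflux) saturates both alkenes without touching acetal, benzyl ether or C–F, giving benzyl ether acetal F10.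
- BCl3 with pentamethylbenzene in CH2Cl2 at −78 °C removes the benzyl group selectively over the methyl ether.
- Work-up with 1 M HCl in THF completes acetal hydrolysis, and the route is rejoined at 13.

Further compounds
F1 | step 8 | {4-[5-(2-(3-benzyloxyphenyl)ethenyl)-2-methoxyphenoxy]phenyl}methanol (E/Z mixture) | COc1ccc(C=Cc2cccc(OCc3ccccc3)c2)cc1Oc1ccc(CO)cc1
F2 | step 8 | 3-[2-(3-[4-(hydroxymethyl)phenoxy]-4-methoxyphenyl)ethyl]phenol | COc1ccc(CCc2cccc(O)c2)cc1Oc1ccc(CO)cc1
F3 | step 8 | 2-{3-[2-(3-[4-(hydroxymethyl)phenoxy]-4-methoxyphenyl)ethyl]phenoxy}-5-methoxybenzaldehyde | COc1ccc(Oc2cccc(CCc3ccc(OC)c(Oc4ccc(CO)cc4)c3)c2)c(C=O)c1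
F4 | step 8 | formyl phosphonium bromide derived from F3 | [Br-].COc1ccc(Oc2cccc(CCc3ccc(OC)c(Oc4ccc(C[P+](c5ccccc5)(c5ccccc5)c5ccccc5)cc4)c3)c2)c(C=O)c1
F5 | step 8 | macrocyclic stilbene, rings A and C as methyl ethers (E/Z mixture) | COc1ccc2c(c1)C=Cc1ccc(cc1)Oc1cc(ccc1OC)CCc1cccc(c1)O2
F6 | step 8 | macrocyclic dimethyl ether of the target | COc1ccc2c(c1)CCc1ccc(cc1)Oc1cc(ccc1OC)CCc1cccc(c1)O2
F7 | step 9 | macrocyclic ring A 1-hydroxyethyl compound (racemic) | CC(O)c1ccc2c(c1)CCc1ccc(cc1)Oc1cc(ccc1OC)CCc1cccc(c1)O2
F8 | step 9 | macrocyclic ring A methyl ketone | CC(=O)c1ccc2c(c1)CCc1ccc(cc1)Oc1cc(ccc1OC)CCc1cccc(c1)O2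
F9 | step 9 | macrocyclic ring A aryl acetate | CC(=O)Oc1ccc2c(c1)CCc1ccc(cc1)Oc1cc(ccc1OC)CCc1cccc(c1)O2
F10 | step 7 | saturated benzyl ether acetal | COc1ccc(CCc2cccc(OCc3ccccc3)c2)cc1Oc1ccc(CCc2cc(ccc2F)C2OCCO2)cc1
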